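**Retrosynthetic overview**
- Amide C–N bond: target ⇒ 2-amino-3-(2-methylpyridin-4-yl)phenol + 13-(acetylsulfanyl)tridecanoyl chloride.
- Side chain: C–S bond by radical thiol-ene addition of thioacetic acid to tridec-12-enoic acid, itself from 11-bromoundec-1-ene by malonic ester synthesis.
- Aminophenol ⇒ (nitro reduction, O-demethylation) 4-(3-methoxy-2-nitrophenyl)-2-methylpyridine; pyridine ring ⇒ 3-aryl-5-oxohexanal + hydroxylamine.
- Key C–C bond (C4–C5 of the future pyridine): intermolecular Michael-type (Hosomi–Sakurai) addition of allyltrimethylsilane to the aryl enone, then ozonolysis; the enone comes from 3-methoxy-2-nitrobenzaldehyde by Wittig olefination.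
- Ring order: the benzene ring is bought; the pyridine ring is the only ring built, after the key C–C bond and before the amide coupling.

Assumption: the target is achiral (no stereocentre, freely rotating biaryl axis), so no enantiocontrol is needed and the compound is made as drawn.

**Route**

Step 1
Reactants: 1 3-methoxy-2-nitrobenzaldehyde; 2 1-(triphenylphosphoranylidene)propan-2-one
Product: 3 (E)-4-(3-methoxy-2-nitrophenyl)but-3-en-2-one
Conditions: toluene, 90 °C, 12 h
Reagents that add atoms: none
Why: Wittig olefination with a ketone-stabilised ylide is reliable for the electrophilic ortho-nitrobenzaldehyde, gives the E-enone selectively, and avoids the indigo-type (Baeyer–Drewsen) side reaction that a basic aldol condensation with acetone would risk.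

Step 2
Reactants: 3 (E)-4-(3-methoxy-2-nitrophenyl)but-3-en-2-one; 4 allyltrimethylsilane
Product: 6 rac-4-(3-methoxy-2-nitrophenyl)hept-6-en-2-one, via trichlorotitanium enolate 5 (not isolated)
Conditions: TiCl4 (1.2 equiv), CH2Cl2, −78 → −30 °C; then H2O
Reagents that add atoms: none
Why: Hosomi–Sakurai reaction, an intermolecular Michael-type 1,4-addition of the allylsilane to the TiCl4-activated enone, forms the C4–C5 bond of the future pyridine; the new benzylic stereocentre forms as a racemate and is erased on aromatisation in step 4.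

Step 3
Reactants: 6 rac-4-(3-methoxy-2-nitrophenyl)hept-6-en-2-one
Product: 8 rac-3-(3-methoxy-2-nitrophenyl)-5-oxohexanal, via ozonide 7 (not isolated)
Conditions: O3, CH2Cl2, −78 °C; then PPh3, −78 °C → rt; used crude
Reagents that add atoms: ozone, [O-][O+]=O
Why: Ozonolysis with reductive work-up cleaves only the terminal alkene (the nitro-deactivated arene and the ketone are inert at −78 °C) and unmasks the 1,5-ketoaldehyde.

Step 4
Reactants: 8 rac-3-(3-methoxy-2-nitrophenyl)-5-oxohexanal
Product: 11 4-(3-methoxy-2-nitrophenyl)-2-methylpyridine, via aldoxime 9 (not isolated), via N-hydroxy-1,4-dihydropyridine 10 (not isolated)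
Conditions: NH2OH·HCl (2 equiv), EtOH, reflux; then aq NaHCO3
Reagents that add atoms: hydroxylamine hydrochloride, Cl.NO
Why: Cyclocondensation of a 1,5-dicarbonyl compound with hydroxylamine (oxime formation, ring closure on the ketone, loss of three molecules of water with the N–O bond as internal oxidant) gives the aromatic pyridine without an external oxidant and destroys the stereocentre.

Step 5
Reactants: 11 4-(3-methoxy-2-nitrophenyl)-2-methylpyridine
Product: 12 3-(2-methylpyridin-4-yl)-2-nitrophenol
Conditions: 48% aq HBr, AcOH, reflux; then aq NaHCO3 to pH 7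
Reagents that add atoms: none
Why: Acid-mediated aryl methyl ether cleavage (SN2 attack of bromide on the protonated methoxy group) is facile for ortho-nitroanisoles and leaves the nitro group and the protonated pyridine untouched.

Step 6
Reactants: 12 3-(2-methylpyridin-4-yl)-2-nitrophenol
Product: 13 2-amino-3-(2-methylpyridin-4-yl)phenol
Conditions: H2 (1 atm), 10% Pd/C, MeOH, rt; filtered under N2 and used at once
Reagents that add atoms: none
Why: Catalytic hydrogenation reduces the aromatic nitro group cleanly to the aniline, while the pyridine ring is not reduced at 1 atm and rt under neutral conditions.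

Step 7
Reactants: 14 11-bromoundec-1-ene; 15 diethyl malonate
Product: 17 diethyl 2-(undec-10-en-1-yl)propanedioate, via sodium diethyl malonate 16 (not isolated)
Conditions: NaOEt, EtOH, reflux (malonate in excess)
Reagents that add atoms: none
Why: Malonic ester alkylation is an SN2 substitution of the unhindered primary bromide by the malonate enolate, and excess malonate suppresses dialkylation.

Step 8
Reactants: 17 diethyl 2-(undec-10-en-1-yl)propanedioate
Product: 19 2-(undec-10-en-1-yl)propanedioic acid, via dipotassium malonate salt 18 (not isolated)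
Conditions: KOH, EtOH/H2O, reflux; then conc. HCl, 0 °C
Reagents that add atoms: KOH, [K+].[OH-]
Why: Saponification (acyl-oxygen ester hydrolysis) of both ethyl esters is irreversible and the isolated terminal alkene is inert to hydroxide.

Step 9
Reactants: 19 2-(undec-10-en-1-yl)propanedioic acid
Product: 20 tridec-12-enoic acid
Conditions: neat, 170 °C, until gas evolution stops
Reagents that add atoms: none
Why: Thermal decarboxylation of a malonic acid through a six-membered cyclic transition state needs no reagent and leaves the remote terminal alkene in place.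

Step 10
Reactants: 20 tridec-12-enoic acid; 21 thioacetic S-acid
Product: 22 13-(acetylsulfanyl)tridecanoic acid
Conditions: AIBN (5 mol %), toluene, 80 °C
Reagents that add atoms: none
Why: Radical thiol-ene addition is a chain process in which the acetylthiyl radical adds to the terminal carbon, so only the anti-Markovnikov primary thioacetate forms and the carboxylic acid does not interfere.

Step 11
Reactants: 22 13-(acetylsulfanyl)tridecanoic acid
Product: 23 13-(acetylsulfanyl)tridecanoyl chloride
Conditions: (COCl)2, DMF (cat.), CH2Cl2, 0 °C → rt; evaporated, used crude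
Reagents that add atoms: oxalyl chloride, O=C(Cl)C(=O)Cl
Why: Acid chloride formation under DMF (Vilsmeier-type) catalysis is mild and gives only gaseous by-products, and S-acetyl thioesters are known to survive it.

Step 12
Reactants: 13 2-amino-3-(2-methylpyridin-4-yl)phenol; 23 13-(acetylsulfanyl)tridecanoyl chloride
Product: 24 Echinoclathrine B
Conditions: NaHCO3 (3 equiv), THF, 0 °C → rt, 23 (1.0 equiv) added slowly
Reagents that add atoms: none
Why: Chemoselective N-acylation (amide formation with an acid chloride) works because the aniline is more nucleophilic than the un-ionised phenol under NaHCO3 and any O-acyl isomer rearranges by O→N acyl shift, while the thioacetate is untouched.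

**Compound list**
1 | 3-methoxy-2-nitrobenzaldehyde | COc1cccc(C=O)c1[N+](=O)[O-] | starting material
2 | 1-(triphenylphosphoranylidene)propan-2-one | CC(=O)C=P(c1ccccc1)(c1ccccc1)c1ccccc1 | starting material
3 | (E)-4-(3-methoxy-2-nitrophenyl)but-3-en-2-one | COc1cccc(/C=C/C(C)=O)c1[N+](=O)[O-] | intermediate
4 | allyltrimethylsilane | C=CC[Si](C)(C)C | starting material
5 | trichlorotitanium enolate of 6, trichloro{[4-(3-methoxy-2-nitrophenyl)hepta-2,6-dien-2-yl]oxy}titanium (racemic) | COc1cccc(C(CC=C)C=C(C)O[Ti](Cl)(Cl)Cl)c1[N+](=O)[O-] | intermediate (not isolated)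
6 | rac-4-(3-methoxy-2-nitrophenyl)hept-6-en-2-one | COc1cccc(C(CC=C)CC(C)=O)c1[N+](=O)[O-] | intermediate
7 | ozonide, 4-(3-methoxy-2-nitrophenyl)-5-(1,2,4-trioxolan-3-yl)pentan-2-one (racemic diastereomer mixture) | COc1cccc(C(CC2OCOO2)CC(C)=O)c1[N+](=O)[O-] | intermediate (not isolated)
8 | rac-3-(3-methoxy-2-nitrophenyl)-5-oxohexanal | COc1cccc(C(CC=O)CC(C)=O)c1[N+](=O)[O-] | intermediate
9 | aldoxime, rac-6-(hydroxyimino)-4-(3-methoxy-2-nitrophenyl)hexan-2-one | COc1cccc(C(CC=NO)CC(C)=O)c1[N+](=O)[O-] | intermediate (not isolated)
10 | N-hydroxy-1,4-dihydropyridine, rac-4-(3-methoxy-2-nitrophenyl)-2-methylpyridin-1(4H)-ol | COc1cccc(C2C=CN(O)C(C)=C2)c1[N+](=O)[O-] | intermediate (not isolated)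
11 | 4-(3-methoxy-2-nitrophenyl)-2-methylpyridine | COc1cccc(-c2ccnc(C)c2)c1[N+](=O)[O-] | intermediate
12 | 3-(2-methylpyridin-4-yl)-2-nitrophenol | Oc1cccc(-c2ccnc(C)c2)c1[N+](=O)[O-] | intermediate
13 | 2-amino-3-(2-methylpyridin-4-yl)phenol | Nc1c(O)cccc1-c1ccnc(C)c1 | intermediate
14 | 11-bromoundec-1-ene | C=CCCCCCCCCCBr | starting material
15 | diethyl malonate | CCOC(=O)CC(=O)OCC | starting material
16 | sodium diethyl malonate | CCOC(=O)[CH-]C(=O)OCC.[Na+] | intermediate (not isolated)
17 | diethyl 2-(undec-10-en-1-yl)propanedioate | C=CCCCCCCCCCC(C(=O)OCC)C(=O)OCC | intermediate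
18 | dipotassium 2-(undec-10-en-1-yl)propanedioate | C=CCCCCCCCCCC(C(=O)[O-])C(=O)[O-].[K+].[K+] | intermediate (not isolated)
19 | 2-(undec-10-en-1-yl)propanedioic acid | C=CCCCCCCCCCC(C(=O)O)C(=O)O | intermediate
20 | tridec-12-enoic acid | C=CCCCCCCCCCCC(=O)O | intermediate
21 | thioacetic S-acid | CC(=O)S | starting material
22 | 13-(acetylsulfanyl)tridecanoic acid | CC(=O)SCCCCCCCCCCCCC(=O)O | intermediate
23 | 13-(acetylsulfanyl)tridecanoyl chloride | CC(=O)SCCCCCCCCCCCCC(=O)Cl | intermediate
24 | Echinoclathrine B, S-(13-{[2-hydroxy-6-(2-methylpyridin-4-yl)phenyl]amino}-13-oxotridecyl) ethanethioate | CC(=O)SCCCCCCCCCCCCC(=O)Nc1c(O)cccc1-c1ccnc(C)c1 | target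

**Summary**
Total step count: 12. Longest linear sequence: 7 steps (steps 1–6, then step 12); the side-chain branch is steps 7–11.

**Steps most likely to fail, with fallbacks**

Step 2 (conjugate allylation of the ortho-nitroaryl enone; risks are 1,2-addition, nitro-group participation and sluggish reaction). The fallback sets out from 1 and comes back at 11, bypassing steps 2–4 with a Kröhnke pyridine synthesis. Aldehyde 1 is olefinated with (triphenylphosphoranylidene)acetaldehyde (toluene, 80 °C) to (E)-3-(3-methoxy-2-nitrophenyl)prop-2-enal F1. F1 is heated with commercial 1-(2-oxopropyl)pyridinium chloride and NH4OAc in AcOH/MeOH. The pyridinium ylide adds in a Michael reaction to give 1-[4-(3-methoxy-2-nitrophenyl)-2,6-dioxohexan-3-yl]pyridin-1-ium chloride F2 (not isolated). F2 condenses with ammonia and expels pyridine to give 11 directly.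

Step 4 (ring closure of the sensitive ketoaldehyde; the risk is intramolecular aldol or oligomerisation before the oxime cyclises). The fallback sets out from 8 and comes back at 11. Hydroxylamine as internal oxidant is replaced by ammonia condensation and a separate dehydrogenation. 8 is stirred with NH4OAc in AcOH at 60 °C to give 4-(3-methoxy-2-nitrophenyl)-2-methyl-1,4-dihydropyridine F3. F3 is taken up in CH2Cl2 without purification and aromatised with DDQ (1.1 equiv, rt) to 11.

Step 12 (N- versus O-acylation of the hindered, air-sensitive aminophenol; the risk is O-acyl or N,O-diacyl products that cannot be cleaved selectively beside the thioacetate). The fallback sets out from 13 and comes back at 24, using temporary phenol protection. 13 is O-silylated with TBSCl and imidazole in DMF to 2-{[tert-butyl(dimethyl)silyl]oxy}-6-(2-methylpyridin-4-yl)aniline F4. F4 is acylated with 23 (pyridine, 4-(dimethylamino)pyridine cat., CH2Cl2, rt → 40 °C) to S-[13-({2-[(tert-butyldimethylsilyl)oxy]-6-(2-methylpyridin-4-yl)phenyl}amino)-13-oxotridecyl] ethanethioate F5. F5 is desilylated with TBAF buffered with AcOH (1:1, THF, 0 °C), which spares the thioester, to give 24.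

**Further compounds**
F1 | step 2 | (E)-3-(3-methoxy-2-nitrophenyl)prop-2-enal | COc1cccc(/C=C/C=O)c1[N+](=O)[O-]
F2 | step 2 | 1-[4-(3-methoxy-2-nitrophenyl)-2,6-dioxohexan-3-yl]pyridin-1-ium chloride (racemic diastereomer mixture) | COc1cccc(C(CC=O)C(C(C)=O)[n+]2ccccc2)c1[N+](=O)[O-].[Cl-]
F3 | step 4 | rac-4-(3-methoxy-2-nitrophenyl)-2-methyl-1,4-dihydropyridine | COc1cccc(C2C=CNC(C)=C2)c1[N+](=O)[O-]
F4 | step 12 | 2-{[tert-butyl(dimethyl)silyl]oxy}-6-(2-methylpyridin-4-yl)aniline | CC(C)(C)[Si](C)(C)Oc1cccc(-c2ccnc(C)c2)c1N
F5 | step 12 | S-[13-({2-[(tert-butyldimethylsilyl)oxy]-6-(2-methylpyridin-4-yl)phenyl}amino)-13-oxotridecyl] ethanethioate | CC(=O)SCCCCCCCCCCCCC(=O)Nc1c(O[Si](C)(C)C(C)(C)C)cccc1-c1ccnc(C)c1
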